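## Analysis of the target

The target is a 2'→8'' biflavonoid. It joins a (2S)-eriodictyol unit (rings A and C with O1, C2–C4 and C4a–C8a; ring B with C1'–C6') to a luteolin unit (rings A'' and C'' with O1'' and C2''–C8a''; ring B'' with C1'''–C6''') through the bond C2'–C8''. C2 is the only stereocentre. It is benzylic, carries the aryl ether oxygen O1 and lies β to the C4 ketone, so base, hot acid or oxidation of ring B can open ring C to the chalcone and erase it. The bond C2'–C8'' has four ortho neighbours (C1' bearing C2, C3'–OH, C7''–OH and C8a''–O1''), which makes it the most crowded bond of the molecule and very probably a stereogenic axis that the given structure leaves open. Both of its ends are regiochemical problems: C2' is the more hindered of the two positions ortho to C1', and C8'' must be told from the nearly equivalent C6''. Eight free phenols, four of them in two catechols, make the final compound sensitive to air and base, so they must be masked by groups that leave under neutral conditions. The plan rests on ring B, where four contiguous substituted carbons, C1' (bearing C2), C2' (bearing C8''), C3' (OH) and C4' (OH), are followed by two CH groups, C5' and C6'. This is the pattern that arises when an alkyne C1'≡C2' adds across a 3-alkoxyfuran whose carbons become C3'–C6' and whose ring oxygen stays on C3', so ring B can be grown around a bond to C8'' that is already in place.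

## Retrosynthetic reasoning

**19 from 18.** The eight O–benzyl bonds of 18 are cut last. Hydrogenolysis is neutral, so it touches neither C2 nor the two catechols. One kind of protecting group for all eight phenols costs a single step at the end.

**18 from 16 through 17.** The bond O1–C2 is cut. C2 is set as late as possible because every further basic or acidic step puts it at risk. The forward reaction is a catalytic enantioselective oxa-Michael ring closure. A tert-butyl ester on C3 makes the acceptor 16 a good hydrogen-bond partner for the catalyst, and it leaves as gas from 17 in the same flask.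

**16 from 14 and 15.** The bond C2=C3 is cut, which splits the molecule into the biaryl aldehyde 14 and the ring A ketoester 15. The forward reaction is a condensation that needs only an aldehyde on C1'. Compound 15 comes in one step from 2, which also serves as the source of ring A''.

**14 from 13, and 13 from 9 and 11 through 12.** This is the key disconnection. Two bonds of ring B are cut, C2'–C3' and C1'–C6', and the bond C2'–C8'' is left untouched. Ring B falls apart into the alkyne carbons of the ynal 9 (C1' and C2') and the furan 11 (C3'–C6' and O3'). Three things are gained: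
- No bond has to be made between two crowded aromatic carbons.
- The order CHO, aryl, OH, OBn around ring B follows from the polarity of the two partners.
- The step loses no atom.

**9 from 6 and 7 through 8.** The bond between C8'' and the alkyne carbon is cut. A linear alkyne feels little of the two ortho oxygen substituents at C8'', so this coupling is far easier than an aryl–aryl coupling at the same carbon. Compound 7 brings C2', C1' and the future C2 in masked form.

**6 from 5, 5 from 3 and 4, 3 from 2, 2 from 1.** Ring C'' is cut at O1''–C2'' and C2''=C3''. The choice between C8'' and C6'' is made on the acetophenone 3, where only one phenol is free. The iodine next to that phenol must end up at C8'' once that oxygen has become O1''.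

**11 from 10.** The C–O bond of the furan ether is cut. The benzyl group is chosen so that O4' leaves with all the other groups in the last step.

## Alternatives that were turned down

**Alternative 1:** the textbook cut at C2'–C8''. The forward key step is a Suzuki–Miyaura coupling of the iodide 6 with the ring B boronate A1, which would give 14 directly. Four reasons count against it:
- The bond would be made between two carbons that together carry four ortho substituents, so transmetalation and reductive elimination are both slowed.
- The C–B bond of A1 lies between a formyl and a benzyloxy group and is set up for protodeboronation under the basic conditions.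
- Compound 6 is an electron-rich iodide flanked on both sides, which adds slowly to zerovalent palladium and tends to be reduced.
- A1 needs a protecting-group exchange, a benzylation and a borylation of its own, so this cut takes as many steps from 6 to 14 as the chosen route does. It wins nothing in length while the risk sits in the least forgiving bond.

**Alternative 2:** a cut at C2–C1'. The forward key step is an enantioselective conjugate addition of the biaryl boronic acid A2 to the chromone A3. The catalyst would be Pd(OCOCF3)2 with a pyridine–oxazoline ligand or [RhCl(C2H4)2]2 with a chiral diene, and the product would be 18 with C2 set in the union. Three reasons count against it: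
- The aryl group to be transferred carries a whole flavone in its ortho position, and in the insertion step this group must lie over the chromone on the metal, so protodeboronation should win.
- A3 is a vinylogous ester that is further deactivated by two donor oxygens.
- A2 still contains the bond C2'–C8'', so the hardest problem is only moved, not solved.

**Alternative 3:** a cut through rings A'' and C'', at C4a''–C8a'' and O1''–C2''. The forward key step is the biomimetic folding of the poly-β-carbonyl ester A4, by Claisen condensation to the acylphloroglucinol A5 and then cyclodehydration to the flavone. Three reasons count against it: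
- A5 has two phenols ortho to the diketone side chain. Closure through the less hindered one gives the 6-aryl isomer A6, and nothing in the structure favours the 8-aryl isomer that is needed.
- A4 has several competing aldol and pyrone modes of folding.
- Assembling A4 from an arylacetate would take more steps than ring A'' is worth, because ring A'' can be bought as 1.

Key step: step 7

Assumption: the given structure fixes only C2 (S) and leaves the axis C2'–C8'' open, so the axis is not controlled. Compounds 13–16 are racemic about it, and 17–19 may each be a pair of (2S) atropisomers, to be separated by chromatography at 18 or 19 if they do not interconvert.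

Short name used below: tetra-O-benzylluteolin-8-yl = 5,7-bis(benzyloxy)-2-[3,4-bis(benzyloxy)phenyl]-4-oxo-4H-chromen-8-yl.

## Steps

Step 1
Reactants: 1 1-(2,4,6-trihydroxyphenyl)ethan-1-one (phloroacetophenone)
Product: 2 1-[2,4-bis(benzyloxy)-6-hydroxyphenyl]ethan-1-one
Conditions: BnBr (2.1 equiv), K2CO3, DMF, rt to 50 °C
Reagents that add atoms: benzyl bromide, BrCc1ccccc1
Why: Williamson ether synthesis; after two benzylations the last phenol is held in a strong hydrogen bond to the acetyl carbonyl and should stay free when only two equivalents of the halide are offered.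

Step 2
Reactants: 2 1-[2,4-bis(benzyloxy)-6-hydroxyphenyl]ethan-1-one
Product: 3 1-[4,6-bis(benzyloxy)-2-hydroxy-3-iodophenyl]ethan-1-one
Conditions: NIS (1.0 equiv), TFA (cat.), MeCN, 0 °C to rt
Reagents that add atoms: N-iodosuccinimide, O=C1CCC(=O)N1I
Why: Electrophilic aromatic iodination; both free ring positions are activated by three oxygens, but the one between the small free OH and one benzyloxy group is less crowded than the one between two benzyloxy groups, so iodine should enter next to the free phenol, at the future C8''.

Step 3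
Reactants: 3 1-[4,6-bis(benzyloxy)-2-hydroxy-3-iodophenyl]ethan-1-one; 4 3,4-bis(benzyloxy)benzaldehyde
Product: 5 (E)-1-[4,6-bis(benzyloxy)-2-hydroxy-3-iodophenyl]-3-[3,4-bis(benzyloxy)phenyl]prop-2-en-1-one
Conditions: KOH (aq, excess), EtOH–THF, rt; then dilute aq HCl
Reagents that add atoms: none
Why: Claisen–Schmidt condensation of a methyl ketone with an aldehyde that cannot enolise; the conjugated E-enone is the stable product, and the aryl iodide and benzyl ethers are inert to aqueous base.

Step 4
Reactants: 5 (E)-1-[4,6-bis(benzyloxy)-2-hydroxy-3-iodophenyl]-3-[3,4-bis(benzyloxy)phenyl]prop-2-en-1-one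
Product: 6 5,7-bis(benzyloxy)-2-[3,4-bis(benzyloxy)phenyl]-8-iodo-4H-chromen-4-one (8-iodo-tetra-O-benzylluteolin)
Conditions: I2 (10 mol %), DMSO, 120 °C
Reagents that add atoms: none
Why: Oxidative cyclisation of a 2'-hydroxychalcone with iodine in DMSO (oxa-Michael closure, α-iodination, loss of HI, reoxidation of HI by DMSO). Only one phenol is free, so it becomes O1'' and the iodine next to it must stand at C8''.

Step 5
Reactants: 6 8-iodo-tetra-O-benzylluteolin; 7 3,3-diethoxyprop-1-yne
Product: 9 3-(tetra-O-benzylluteolin-8-yl)prop-2-ynal, via diethyl acetal 8 (not isolated)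
Conditions: PdCl2(PPh3)2 (5 mol %), CuI (10 mol %), Et3N–DMF, 60 °C; then dilute aq HCl, THF, rt
Reagents that add atoms: water, O
Why: Sonogashira coupling; the rod-shaped copper acetylide reaches the flanked carbon C8'' far more easily than an aryl nucleophile would. The propargylic acetal is then hydrolysed by dilute acid, which leaves benzyl ethers and the flavone untouched.

Step 6
Reactants: 10 3-bromofuran
Product: 11 3-(benzyloxy)furan
Conditions: BnOH (2 equiv), CuI (10 mol %), 3,4,7,8-tetramethyl-1,10-phenanthroline (20 mol %), Cs2CO3, toluene, 110 °C, sealed tube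
Reagents that add atoms: benzyl alcohol, OCc1ccccc1
Why: Ullmann-type copper-catalysed C–O coupling of a heteroaryl bromide with a primary alcohol; the β-position of furan has no other leaving group and the product is stable to base.

Step 7
Reactants: 9 3-(tetra-O-benzylluteolin-8-yl)prop-2-ynal; 11 3-(benzyloxy)furan
Product: 13 4-(benzyloxy)-3-hydroxy-2-(tetra-O-benzylluteolin-8-yl)benzaldehyde, via oxanorbornadiene cycloadduct 12 (not isolated)
Conditions: 11 (3 equiv), toluene, 80 °C, sealed tube; then removal of excess 11 in vacuo, PPTS (10 mol %), CH2Cl2, rt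
Reagents that add atoms: none
Why: Normal-electron-demand Diels–Alder reaction of an electron-rich furan with an acetylenic aldehyde, followed by the acid-induced isomerisation of the 7-oxanorbornadiene to a phenol; both are known reaction types, and the cycloaddition of acceptor-substituted aryl alkynes with oxygenated dienes is an established way to tri- and tetra-ortho-substituted biaryls. The benzyloxy group gives furan C2 the largest HOMO coefficient and the formyl group gives the alkyne carbon bound to C8'' the largest LUMO coefficient, so these two carbons join (C3'–C2') while furan C5 joins the formyl-bearing carbon (C6'–C1'), which is the para orientation expected of a diene with a donor on an inner carbon. Ring B is thus closed by an intermolecular [4+2] cycloaddition that forms two C–C bonds; the bond C2'–C8' ' is not formed here, because it was laid down in step 5 as an unhindered aryl–alkynyl bond and becomes a crowded biaryl bond only when the ring grows around it. In 12 the bridging oxygen sits on C6' as part of a vinylogous acetal (O–C6'–C5'=C4'–OBn), so a trace of acid should ionise C6'–O and not C3'–O, and loss of the proton on C3' then aromatises the ring and leaves the former furan oxygen as the C3' hydroxyl next to C4'–OBn. The aromatisation is irreversible and drains the reversible cycloaddition. No stereocentre survives, since both bridgeheads of 12 become sp2 carbons, and the new axis forms as a racemate. The step needs regioselectivity (secured by the matched polarisation of both partners), selectivity in the opening of the bridge (secured by the benzyloxy donor) and chemoselectivity for the ynal over C2''=C3'' of the flavone, which is a vinylogous ester and a far poorer dienophile.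

Step 8
Reactants: 13 4-(benzyloxy)-3-hydroxy-2-(tetra-O-benzylluteolin-8-yl)benzaldehyde
Product: 14 3,4-bis(benzyloxy)-2-(tetra-O-benzylluteolin-8-yl)benzaldehyde
Conditions: BnBr (1.5 equiv), K2CO3, DMF, 60 °C
Reagents that add atoms: benzyl bromide, BrCc1ccccc1
Why: Williamson ether synthesis on the only free phenol; masking O3' keeps a second acidic OH away from the hydrogen-bonding catalyst of step 11.

Step 9
Reactants: 2 1-[2,4-bis(benzyloxy)-6-hydroxyphenyl]ethan-1-one
Product: 15 tert-butyl 3-[2,4-bis(benzyloxy)-6-hydroxyphenyl]-3-oxopropanoate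
Conditions: LiHMDS (3.2 equiv), THF, −78 °C; Boc2O (1.1 equiv), −78 to 0 °C; then dilute aq HCl
Reagents that add atoms: di-tert-butyl dicarbonate, CC(C)(C)OC(=O)OC(=O)OC(C)(C)C
Why: Claisen-type C-acylation of the lithium dianion of an o-hydroxyacetophenone, whose enolate carbon is the more reactive site. The third equivalent of base takes up the acidic product, and the bulky ester resists lactonisation to a 4-hydroxycoumarin at low temperature.

Step 10
Reactants: 14 3,4-bis(benzyloxy)-2-(tetra-O-benzylluteolin-8-yl)benzaldehyde; 15 tert-butyl 3-[2,4-bis(benzyloxy)-6-hydroxyphenyl]-3-oxopropanoate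
Product: 16 tert-butyl 2-[2,4-bis(benzyloxy)-6-hydroxybenzoyl]-3-[3,4-bis(benzyloxy)-2-(tetra-O-benzylluteolin-8-yl)phenyl]prop-2-enoate (alkene isomers)
Conditions: piperidine (20 mol %), AcOH (20 mol %), molecular sieves 4 Å, toluene, rt
Reagents that add atoms: none
Why: Knoevenagel condensation of a β-ketoester with an aromatic aldehyde that has one free ortho position (C6'–H). Buffered amine catalysis at room temperature and removal of water should give the alkylidene compound before the phenol adds.

Step 11
Reactants: 16 tert-butyl 2-[2,4-bis(benzyloxy)-6-hydroxybenzoyl]-3-[3,4-bis(benzyloxy)-2-(tetra-O-benzylluteolin-8-yl)phenyl]prop-2-enoate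
Product: 18 (2S)-5,7-bis(benzyloxy)-2-[3,4-bis(benzyloxy)-2-(tetra-O-benzylluteolin-8-yl)phenyl]chroman-4-one, via flavanone 3-carboxylate 17 (not isolated)
Conditions: 9-amino-9-deoxy-epi-cinchona 3,5-bis(trifluoromethyl)phenyl thiourea (10 mol %; the quinine- or quinidine-derived pseudoenantiomer that gives the 2S sense), toluene, −25 °C; then TsOH·H2O, 80 °C
Reagents that add atoms: none
Why: Enantioselective intramolecular oxa-Michael addition (6-endo-trig) under bifunctional thiourea–amine catalysis. The thiourea binds the 1,3-dicarbonyl unit and the quinuclidine nitrogen activates the phenol, so O1 is delivered to one face of C2 and the catalyst sets the 2S configuration. Acid then cleaves the tert-butyl ester and the β-keto acid loses CO2, which also removes the labile centre at C3.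

Step 12
Reactants: 18 (2S)-5,7-bis(benzyloxy)-2-[3,4-bis(benzyloxy)-2-(tetra-O-benzylluteolin-8-yl)phenyl]chroman-4-one
Product: 19 8-{6-[(2S)-5,7-dihydroxy-4-oxochroman-2-yl]-2,3-dihydroxyphenyl}-2-(3,4-dihydroxyphenyl)-5,7-dihydroxy-4H-chromen-4-one (target)
Conditions: H2 (1 atm), 10% Pd/C, THF–MeOH, rt
Reagents that add atoms: none
Why: Catalytic hydrogenolysis of eight primary benzyl aryl ethers under neutral conditions, which cannot open ring C and so keeps C2. The conjugated C2''=C3'' bond and the crowded secondary C2–O1 bond react much more slowly than primary benzyl ethers.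

## Compound list

1 | 1-(2,4,6-trihydroxyphenyl)ethan-1-one | CC(=O)c1c(O)cc(O)cc1O | starting material
2 | 1-[2,4-bis(benzyloxy)-6-hydroxyphenyl]ethan-1-one | CC(=O)c1c(O)cc(OCc2ccccc2)cc1OCc1ccccc1 | intermediate
3 | 1-[4,6-bis(benzyloxy)-2-hydroxy-3-iodophenyl]ethan-1-one | CC(=O)c1c(O)c(I)c(OCc2ccccc2)cc1OCc1ccccc1 | intermediate
4 | 3,4-bis(benzyloxy)benzaldehyde | O=Cc1ccc(OCc2ccccc2)c(OCc2ccccc2)c1 | starting material
5 | (E)-1-[4,6-bis(benzyloxy)-2-hydroxy-3-iodophenyl]-3-[3,4-bis(benzyloxy)phenyl]prop-2-en-1-one | O=C(/C=C/c1ccc(OCc2ccccc2)c(OCc2ccccc2)c1)c1c(O)c(I)c(OCc2ccccc2)cc1OCc1ccccc1 | intermediate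
6 | 5,7-bis(benzyloxy)-2-[3,4-bis(benzyloxy)phenyl]-8-iodo-4H-chromen-4-one | O=c1cc(-c2ccc(OCc3ccccc3)c(OCc3ccccc3)c2)oc2c(I)c(OCc3ccccc3)cc(OCc3ccccc3)c12 | intermediate
7 | 3,3-diethoxyprop-1-yne | C#CC(OCC)OCC | starting material
8 | 5,7-bis(benzyloxy)-2-[3,4-bis(benzyloxy)phenyl]-8-(3,3-diethoxyprop-1-yn-1-yl)-4H-chromen-4-one | CCOC(OCC)C#Cc1c(OCc2ccccc2)cc(OCc2ccccc2)c2c(=O)cc(-c3ccc(OCc4ccccc4)c(OCc4ccccc4)c3)oc12 | intermediate
9 | 3-(tetra-O-benzylluteolin-8-yl)prop-2-ynal | O=CC#Cc1c(OCc2ccccc2)cc(OCc2ccccc2)c2c(=O)cc(-c3ccc(OCc4ccccc4)c(OCc4ccccc4)c3)oc12 | intermediate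
10 | 3-bromofuran | Brc1ccoc1 | starting material
11 | 3-(benzyloxy)furan | c1ccc(COc2ccoc2)cc1 | intermediate
12 | 5-(benzyloxy)-3-(tetra-O-benzylluteolin-8-yl)-7-oxabicyclo[2.2.1]hepta-2,5-diene-2-carbaldehyde (racemic) | O=CC1=C(c2c(OCc3ccccc3)cc(OCc3ccccc3)c3c(=O)cc(-c4ccc(OCc5ccccc5)c(OCc5ccccc5)c4)oc23)C2OC1C=C2OCc1ccccc1 | intermediate
13 | 4-(benzyloxy)-3-hydroxy-2-(tetra-O-benzylluteolin-8-yl)benzaldehyde | O=Cc1ccc(OCc2ccccc2)c(O)c1-c1c(OCc2ccccc2)cc(OCc2ccccc2)c2c(=O)cc(-c3ccc(OCc4ccccc4)c(OCc4ccccc4)c3)oc12 | intermediate
14 | 3,4-bis(benzyloxy)-2-(tetra-O-benzylluteolin-8-yl)benzaldehyde | O=Cc1ccc(OCc2ccccc2)c(OCc2ccccc2)c1-c1c(OCc2ccccc2)cc(OCc2ccccc2)c2c(=O)cc(-c3ccc(OCc4ccccc4)c(OCc4ccccc4)c3)oc12 | intermediate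
15 | tert-butyl 3-[2,4-bis(benzyloxy)-6-hydroxyphenyl]-3-oxopropanoate | CC(C)(C)OC(=O)CC(=O)c1c(O)cc(OCc2ccccc2)cc1OCc1ccccc1 | intermediate
16 | tert-butyl 2-[2,4-bis(benzyloxy)-6-hydroxybenzoyl]-3-[3,4-bis(benzyloxy)-2-(tetra-O-benzylluteolin-8-yl)phenyl]prop-2-enoate (alkene isomers) | CC(C)(C)OC(=O)C(=Cc1ccc(OCc2ccccc2)c(OCc2ccccc2)c1-c1c(OCc2ccccc2)cc(OCc2ccccc2)c2c(=O)cc(-c3ccc(OCc4ccccc4)c(OCc4ccccc4)c3)oc12)C(=O)c1c(O)cc(OCc2ccccc2)cc1OCc1ccccc1 | intermediate
17 | tert-butyl (2S)-5,7-bis(benzyloxy)-2-[3,4-bis(benzyloxy)-2-(tetra-O-benzylluteolin-8-yl)phenyl]-4-oxochromane-3-carboxylate (C3 labile) | O=C1C(C(=O)OC(C)(C)C)[C@@H](c2ccc(OCc3ccccc3)c(OCc3ccccc3)c2-c2c(OCc3ccccc3)cc(OCc3ccccc3)c3c(=O)cc(-c4ccc(OCc5ccccc5)c(OCc5ccccc5)c4)oc23)Oc2cc(OCc3ccccc3)cc(OCc3ccccc3)c21 | intermediate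
18 | (2S)-5,7-bis(benzyloxy)-2-[3,4-bis(benzyloxy)-2-(tetra-O-benzylluteolin-8-yl)phenyl]chroman-4-one | O=C1C[C@@H](c2ccc(OCc3ccccc3)c(OCc3ccccc3)c2-c2c(OCc3ccccc3)cc(OCc3ccccc3)c3c(=O)cc(-c4ccc(OCc5ccccc5)c(OCc5ccccc5)c4)oc23)Oc2cc(OCc3ccccc3)cc(OCc3ccccc3)c21 | intermediate
19 | 8-{6-[(2S)-5,7-dihydroxy-4-oxochroman-2-yl]-2,3-dihydroxyphenyl}-2-(3,4-dihydroxyphenyl)-5,7-dihydroxy-4H-chromen-4-one | O=C1C[C@@H](c2ccc(O)c(O)c2-c2c(O)cc(O)c3c(=O)cc(-c4ccc(O)c(O)c4)oc23)Oc2cc(O)cc(O)c21 | target

## Step count and least certain steps

Total step count: 12. Longest linear sequence: 10 steps (steps 1, 2, 3, 4, 5, 7, 8, 10, 11 and 12). Steps 6 and 9 are side branches of one step each.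

**Step 7 (key step).**
- *What may go wrong:* The cycloaddition may be slow because the alkyne carbon that has to bond to furan C2 carries a doubly flanked aryl group. The polar pathway may stop after the first bond, by loss of a proton and return to a substituted furan. Steric repulsion may override the electronic orientation. Excess furan may polymerise once acid is present.
- *Fallback:* It sets out from 6, comes back at 14, and forms the bond C2'–C8'' by cross-coupling with the polarity inverted relative to Alternative 1.
  - Miyaura borylation of 6 (B2pin2, PdCl2(dppf), KOAc, dioxane, 90 °C) gives the flavone 8-boronate F1.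
  - Commercial 2-bromo-3-hydroxy-4-methoxybenzaldehyde F2 is demethylated with BBr3 to 2-bromo-3,4-dihydroxybenzaldehyde F3.
  - F3 is benzylated twice (BnBr, K2CO3) to 3,4-bis(benzyloxy)-2-bromobenzaldehyde F4, whose bromide is activated for oxidative addition by the ortho formyl group.
  - Suzuki–Miyaura coupling of F1 with F4 (Pd(OAc)2, SPhos, K3PO4, toluene–water, 100 °C) gives 14.

**Step 11.**
- *What may go wrong:* The phenol may add without the catalyst, since the 6-benzyloxy group twists the aroyl unit and favours closure. One of the two atropisomers of 16 may be mismatched with the catalyst and lower the facial selectivity. Ring C may open and reclose during the hot acid treatment.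
- *Fallback:* It sets out from 14 (together with 2), comes back at 18, and replaces asymmetric ring closure by a resolution.
  - Claisen–Schmidt condensation of 14 with 2 (KOH, EtOH–THF) gives the 2'-hydroxychalcone F5.
  - NaOAc in refluxing EtOH closes F5 to the racemic flavanone F6.
  - Asymmetric transfer hydrogenation with Cp*RhCl[(R,R)-TsDPEN] in HCO2H–Et3N should reduce the 2R enantiomer to the cis-(2R,4R)-flavan-4-ol F7 and leave 18.
  - F7 can be brought back to F6 by Dess–Martin oxidation and equilibration with base.

**Step 10.**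
- *What may go wrong:* Condensation may be slow at the aldehyde next to the biaryl bond. The amine-induced oxa-Michael addition may occur early, which would give racemic material before the chiral catalyst is present.
- *Fallback:* It sets out from 15 and comes back at 16, with the phenol kept masked during the condensation.
  - Silylation of 15 (TBSCl, imidazole, DMF) gives the silyl ether ketoester F8.
  - Knoevenagel condensation of F8 with 14 gives the silylated alkylidene compound F9.
  - HF·pyridine in THF at 0 °C sets 16 free just before step 11.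

**Step 6.**
- *What may go wrong:* The electron-rich, volatile bromide may convert poorly. The acid- and air-sensitive product may decay during the long heating.
- *Fallback:* It sets out from 7, comes back at 11, and builds the furan ring instead of substituting it.
  - Lithiation of 7 (n-BuLi, THF, −78 °C) and addition to paraformaldehyde gives 4,4-diethoxybut-2-yn-1-ol F10.
  - (Ph3P)AuNTf2 (2 mol %) with benzyl alcohol in CH2Cl2 at rt should cyclise F10 to 11, with loss of ethanol.

**Step 12.**
- *What may go wrong:* Cleavage of the eight ethers may be incomplete as the polar partly deprotected material leaves solution. C2''=C3'' may be slowly saturated, or the benzylic C2–O1 bond may undergo hydrogenolysis.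
- *Fallback:* It sets out from 18, comes back at 19, and is not reductive. BCl3 with pentamethylbenzene as benzyl cation trap in CH2Cl2 at −78 °C removes all benzyl groups at a temperature at which ring C should stay closed. No new compound arises on the way (F0).

## Further compounds

F1 | step 7 | 5,7-bis(benzyloxy)-2-[3,4-bis(benzyloxy)phenyl]-8-(4,4,5,5-tetramethyl-1,3,2-dioxaborolan-2-yl)-4H-chromen-4-one | CC1(C)OB(OC1(C)C)c1c(OCc2ccccc2)cc(OCc2ccccc2)c2c(=O)cc(-c3ccc(OCc4ccccc4)c(OCc4ccccc4)c3)oc12
F2 | step 7 | 2-bromo-3-hydroxy-4-methoxybenzaldehyde | COc1ccc(C=O)c(Br)c1O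
F3 | step 7 | 2-bromo-3,4-dihydroxybenzaldehyde | O=Cc1ccc(O)c(O)c1Br
F4 | step 7 | 3,4-bis(benzyloxy)-2-bromobenzaldehyde | O=Cc1ccc(OCc2ccccc2)c(OCc2ccccc2)c1Br
F5 | step 11 | (E)-1-[2,4-bis(benzyloxy)-6-hydroxyphenyl]-3-[3,4-bis(benzyloxy)-2-(tetra-O-benzylluteolin-8-yl)phenyl]prop-2-en-1-one | O=C(/C=C/c1ccc(OCc2ccccc2)c(OCc2ccccc2)c1-c1c(OCc2ccccc2)cc(OCc2ccccc2)c2c(=O)cc(-c3ccc(OCc4ccccc4)c(OCc4ccccc4)c3)oc12)c1c(O)cc(OCc2ccccc2)cc1OCc1ccccc1
F6 | step 11 | racemic 5,7-bis(benzyloxy)-2-[3,4-bis(benzyloxy)-2-(tetra-O-benzylluteolin-8-yl)phenyl]chroman-4-one | O=C1CC(c2ccc(OCc3ccccc3)c(OCc3ccccc3)c2-c2c(OCc3ccccc3)cc(OCc3ccccc3)c3c(=O)cc(-c4ccc(OCc5ccccc5)c(OCc5ccccc5)c4)oc23)Oc2cc(OCc3ccccc3)cc(OCc3ccccc3)c21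
F7 | step 11 | (2R,4R)-5,7-bis(benzyloxy)-2-[3,4-bis(benzyloxy)-2-(tetra-O-benzylluteolin-8-yl)phenyl]chroman-4-ol | O[C@@H]1C[C@H](c2ccc(OCc3ccccc3)c(OCc3ccccc3)c2-c2c(OCc3ccccc3)cc(OCc3ccccc3)c3c(=O)cc(-c4ccc(OCc5ccccc5)c(OCc5ccccc5)c4)oc23)Oc2cc(OCc3ccccc3)cc(OCc3ccccc3)c21
F8 | step 10 | tert-butyl 3-[2,4-bis(benzyloxy)-6-(tert-butyldimethylsilyloxy)phenyl]-3-oxopropanoate | CC(C)(C)OC(=O)CC(=O)c1c(O[Si](C)(C)C(C)(C)C)cc(OCc2ccccc2)cc1OCc1ccccc1
F9 | step 10 | tert-butyl 2-[2,4-bis(benzyloxy)-6-(tert-butyldimethylsilyloxy)benzoyl]-3-[3,4-bis(benzyloxy)-2-(tetra-O-benzylluteolin-8-yl)phenyl]prop-2-enoate | CC(C)(C)OC(=O)C(=Cc1ccc(OCc2ccccc2)c(OCc2ccccc2)c1-c1c(OCc2ccccc2)cc(OCc2ccccc2)c2c(=O)cc(-c3ccc(OCc4ccccc4)c(OCc4ccccc4)c3)oc12)C(=O)c1c(O[Si](C)(C)C(C)(C)C)cc(OCc2ccccc2)cc1OCc1ccccc1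
F10 | step 6 | 4,4-diethoxybut-2-yn-1-ol | CCOC(OCC)C#CCO
F0 | step 12 | none | none
A1 | alternative 1 | 3,4-bis(benzyloxy)-2-(4,4,5,5-tetramethyl-1,3,2-dioxaborolan-2-yl)benzaldehyde | O=Cc1ccc(OCc2ccccc2)c(OCc2ccccc2)c1B1OC(C)(C)C(C)(C)O1
A2 | alternative 2 | [3,4-bis(benzyloxy)-2-(tetra-O-benzylluteolin-8-yl)phenyl]boronic acid | OB(O)c1ccc(OCc2ccccc2)c(OCc2ccccc2)c1-c1c(OCc2ccccc2)cc(OCc2ccccc2)c2c(=O)cc(-c3ccc(OCc4ccccc4)c(OCc4ccccc4)c3)oc12
A3 | alternative 2 | 5,7-bis(benzyloxy)-4H-chromen-4-one | O=c1ccoc2cc(OCc3ccccc3)cc(OCc3ccccc3)c12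
A4 | alternative 3 | methyl 2-[2,3-bis(benzyloxy)-6-(1,3-dioxolan-2-yl)phenyl]-9-[3,4-bis(benzyloxy)phenyl]-3,5,7,9-tetraoxononanoate | COC(=O)C(C(=O)CC(=O)CC(=O)CC(=O)c1ccc(OCc2ccccc2)c(OCc2ccccc2)c1)c1c(C2OCCO2)ccc(OCc2ccccc2)c1OCc1ccccc1
A5 | alternative 3 | 1-{3-[2,3-bis(benzyloxy)-6-(1,3-dioxolan-2-yl)phenyl]-2,4,6-trihydroxyphenyl}-3-[3,4-bis(benzyloxy)phenyl]propane-1,3-dione | O=C(CC(=O)c1ccc(OCc2ccccc2)c(OCc2ccccc2)c1)c1c(O)cc(O)c(-c2c(C3OCCO3)ccc(OCc3ccccc3)c2OCc2ccccc2)c1O
A6 | alternative 3 | 6-[2,3-bis(benzyloxy)-6-(1,3-dioxolan-2-yl)phenyl]-2-[3,4-bis(benzyloxy)phenyl]-5,7-dihydroxy-4H-chromen-4-one | O=c1cc(-c2ccc(OCc3ccccc3)c(OCc3ccccc3)c2)oc2cc(O)c(-c3c(C4OCCO4)ccc(OCc4ccccc4)c3OCc3ccccc3)c(O)c12
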